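## Retrosynthetic overview
1. Target ⇒ its mono-methyl ether ⇒ (OH-directed ortho/para dibromination) 2-(3,6-dibromo-2-methoxyphenoxy)phenol. The awkward 3,6-dibromo pattern is never made by bromination.
2. The hydroxyphenyl ring is built on the ether oxygen: phenol ⇒ (dehydrogenation) 2-aryloxycyclohex-2-enone ⇒ (intramolecular aldol condensation, loss of the CO2tBu group) δ-keto aldehyde.
3. Key C–C disconnection: δ-keto aldehyde ⇒ tert-butyl 4-aryloxyacetoacetate + acrolein (intermolecular Michael addition). The keto ester ⇒ methyl aryloxyacetate + tert-butyl acetate (crossed Claisen).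
4. Aryloxyacetate ⇒ 3,6-dibromo-2-methoxyphenol + methyl bromoacetate (SN2, so no metal-catalysed C–O coupling next to C–Br). The phenol ⇒ 2,5-dibromoanisole (ortho-lithiation, borylation, oxidation).
5. Ring order: the dibromoanisole ring is bought. The second ring is closed in step 5, aromatised in steps 6–7 and brominated in step 8.

Assumption: the target has no stereocentre and its diaryl ether axis rotates freely, so it is achiral and there is no enantiomer to select. The single stereocentre in 12–14 is racemic, enolisable and erased in step 5.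

## Route

Step 1
Reactants: 1 2,5-dibromoanisole (1,4-dibromo-2-methoxybenzene)
Product: 4 3,6-dibromo-2-methoxyphenol, via 3,6-dibromo-2-methoxyphenyllithium 2 (not isolated), via lithium aryltrimethoxyborate 3 (not isolated)
Conditions: LDA (1.1 equiv, commercial solution), THF, −78 °C, 1 h; B(OMe)3 (1.5 equiv), −78 °C → rt; AcOH, 30% aq H2O2, 0 °C → rt
Reagents that add atoms: hydrogen peroxide OO (the new phenol O); LDA [Li+].CC(C)[N-]C(C)C (Li of 2 and 3 only); trimethyl borate COB(OC)OC (boron part of 3 only)
Why: Directed ortho-metalation followed by borylation–oxidation: the only C–H flanked by both OMe and Br is the most acidic one, the aryllithium is stable to LiBr loss at −78 °C, and the peroxide-induced 1,2-aryl shift puts the OH exactly on the metalated carbon.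

Step 2
Reactants: 4 3,6-dibromo-2-methoxyphenol; 5 methyl bromoacetate
Product: 6 methyl 2-(3,6-dibromo-2-methoxyphenoxy)acetate
Conditions: K2CO3 (1.5 equiv), acetone, reflux
Reagents that add atoms: none
Why: Williamson ether synthesis: the acidic, hindered phenoxide meets an unhindered, activated primary bromide in an SN2 reaction, so the C–O bond that becomes the diaryl ether is made without a metal catalyst that could touch the C–Br bonds.

Step 3
Reactants: 6 methyl 2-(3,6-dibromo-2-methoxyphenoxy)acetate; 7 tert-butyl acetate
Product: 10 tert-butyl 4-(3,6-dibromo-2-methoxyphenoxy)-3-oxobutanoate, via lithium enolate of tert-butyl acetate 8 (not isolated), via lithium enolate of the keto ester 9 (not isolated)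
Conditions: LDA (3.0 equiv), 7 (3.1 equiv), THF, −78 °C; then 6, −78 → −30 °C; AcOH quench
Reagents that add atoms: LDA [Li+].CC(C)[N-]C(C)C (Li of 8 and 9 only)
Why: Crossed Claisen condensation: the preformed tert-butyl acetate enolate does not self-condense at −78 °C and is acylated cleanly by the activated α-aryloxy methyl ester, and immediate deprotonation of the product to 9 stops a second addition.

Step 4 (key fragment union)
Reactants: 10 tert-butyl 4-(3,6-dibromo-2-methoxyphenoxy)-3-oxobutanoate; 11 acrolein
Product: 12 tert-butyl 2-[2-(3,6-dibromo-2-methoxyphenoxy)acetyl]-5-oxopentanoate (racemic)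
Conditions: Et3N (10 mol %), CH2Cl2, 0 °C, slow addition of freshly distilled 11 (1.1 equiv)
Reagents that add atoms: none
Why: Michael addition: only the doubly activated C2–H (pKa about 11) is deprotonated by the amine and the soft enolate adds 1,4 to acrolein, joining the C3 unit to the aryloxy keto ester; the new stereocentre forms racemic, is enolisable and is erased in step 5.

Step 5
Reactants: 12 tert-butyl 2-[2-(3,6-dibromo-2-methoxyphenoxy)acetyl]-5-oxopentanoate
Product: 15 2-(3,6-dibromo-2-methoxyphenoxy)cyclohex-2-en-1-one, via tert-butyl 3-aryloxy-2-oxocyclohex-3-ene-1-carboxylate 13 (not isolated), via 3-aryloxy-2-oxocyclohex-3-ene-1-carboxylic acid 14 (not isolated)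
Conditions: p-TsOH·H2O (0.3 equiv), toluene, 80 °C → reflux (Dean–Stark)
Reagents that add atoms: none
Why: Intramolecular aldol condensation, then acidolysis of the tert-butyl ester and β-keto acid decarboxylation: the ArOCH2 carbon is the only enolisable position that reaches the aldehyde through a six-membered ring (every other pairing gives a four-membered ring), and both ortho positions of the aryl ether are blocked so no benzofuran can form.

Step 6
Reactants: 15 2-(3,6-dibromo-2-methoxyphenoxy)cyclohex-2-en-1-one
Product: 16 {[6-(3,6-dibromo-2-methoxyphenoxy)cyclohexa-1,5-dien-1-yl]oxy}trimethylsilane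
Conditions: TMSOTf (1.3 equiv), Et3N (2 equiv), CH2Cl2, 0 °C; cold aq NaHCO3/pentane work-up, crude oil used at once
Reagents that add atoms: trimethylsilyl triflate C[Si](C)(C)OS(=O)(=O)C(F)(F)F
Why: Soft enolisation (silyl enol ether formation): TMSOTf activates the ketone and Et3N removes the α′-proton to give the 2-silyloxy-1,3-cyclohexadiene without any strong base near the aryl bromides.

Step 7
Reactants: 16 {[6-(3,6-dibromo-2-methoxyphenoxy)cyclohexa-1,5-dien-1-yl]oxy}trimethylsilane
Product: 18 2-(3,6-dibromo-2-methoxyphenoxy)phenol, via aryl trimethylsilyl ether 17 (not isolated)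
Conditions: DDQ (1.1 equiv), toluene, 0 °C → rt; filter; 1 M HCl, THF, rt
Reagents that add atoms: none
Why: DDQ dehydrogenation of a 1,3-cyclohexadiene (hydride abstraction, then proton loss) is driven by aromatisation and delivers the phenol masked as its silyl ether, which shields it from over-oxidation until the acid work-up removes the silyl group.

Step 8
Reactants: 18 2-(3,6-dibromo-2-methoxyphenoxy)phenol
Product: 19 2,4-dibromo-6-(3,6-dibromo-2-methoxyphenoxy)phenol
Conditions: Br2 (2.05 equiv), AcOH, rt
Reagents that add atoms: bromine BrBr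
Why: Electrophilic aromatic bromination: the free OH is by far the strongest director and sends the two bromines to its para and its one free ortho position, while the other ring is deactivated by two bromines and carries a twisted, poorly donating OMe.

Step 9
Reactants: 19 2,4-dibromo-6-(3,6-dibromo-2-methoxyphenoxy)phenol
Product: 20 3,6-dibromo-2-(3,5-dibromo-2-hydroxyphenoxy)phenol (target)
Conditions: BBr3 (3 equiv), CH2Cl2, −78 °C → rt; H2O
Reagents that add atoms: none
Why: Lewis-acid ether cleavage with BBr3: bromide attacks the methyl carbon of the boron-complexed ether in an SN2 step, a pathway that the diaryl ether and the aryl C–Br bonds do not have.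

## Compound list
1 | 2,5-dibromoanisole | COc1cc(Br)ccc1Br | starting material
2 | 3,6-dibromo-2-methoxyphenyllithium | COc1c([Li])c(Br)ccc1Br | intermediate
3 | lithium (3,6-dibromo-2-methoxyphenyl)trimethoxyborate | [Li+].COc1c(Br)ccc(Br)c1[B-](OC)(OC)OC | intermediate
4 | 3,6-dibromo-2-methoxyphenol | COc1c(O)c(Br)ccc1Br | intermediate
5 | methyl bromoacetate | COC(=O)CBr | starting material
6 | methyl 2-(3,6-dibromo-2-methoxyphenoxy)acetate | COC(=O)COc1c(Br)ccc(Br)c1OC | intermediate
7 | tert-butyl acetate | CC(=O)OC(C)(C)C | starting material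
8 | lithium enolate of tert-butyl acetate | [Li+].[CH2-]C(=O)OC(C)(C)C | intermediate
9 | lithium enolate of tert-butyl 4-(3,6-dibromo-2-methoxyphenoxy)-3-oxobutanoate | [Li+].CC(C)(C)OC(=O)[CH-]C(=O)COc1c(Br)ccc(Br)c1OC | intermediate
10 | tert-butyl 4-(3,6-dibromo-2-methoxyphenoxy)-3-oxobutanoate | CC(C)(C)OC(=O)CC(=O)COc1c(Br)ccc(Br)c1OC | intermediate
11 | acrolein | C=CC=O | starting material
12 | tert-butyl 2-[2-(3,6-dibromo-2-methoxyphenoxy)acetyl]-5-oxopentanoate (racemic) | CC(C)(C)OC(=O)C(CCC=O)C(=O)COc1c(Br)ccc(Br)c1OC | intermediate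
13 | tert-butyl 3-(3,6-dibromo-2-methoxyphenoxy)-2-oxocyclohex-3-ene-1-carboxylate (racemic) | CC(C)(C)OC(=O)C1CCC=C(Oc2c(Br)ccc(Br)c2OC)C1=O | intermediate
14 | 3-(3,6-dibromo-2-methoxyphenoxy)-2-oxocyclohex-3-ene-1-carboxylic acid (racemic) | OC(=O)C1CCC=C(Oc2c(Br)ccc(Br)c2OC)C1=O | intermediate
15 | 2-(3,6-dibromo-2-methoxyphenoxy)cyclohex-2-en-1-one | O=C1CCCC=C1Oc1c(Br)ccc(Br)c1OC | intermediate
16 | {[6-(3,6-dibromo-2-methoxyphenoxy)cyclohexa-1,5-dien-1-yl]oxy}trimethylsilane | C[Si](C)(C)OC1=CCCC=C1Oc1c(Br)ccc(Br)c1OC | intermediate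
17 | [2-(3,6-dibromo-2-methoxyphenoxy)phenoxy]trimethylsilane | C[Si](C)(C)Oc1ccccc1Oc1c(Br)ccc(Br)c1OC | intermediate
18 | 2-(3,6-dibromo-2-methoxyphenoxy)phenol | Oc1ccccc1Oc1c(Br)ccc(Br)c1OC | intermediate
19 | 2,4-dibromo-6-(3,6-dibromo-2-methoxyphenoxy)phenol | Oc1c(Br)cc(Br)cc1Oc1c(Br)ccc(Br)c1OC | intermediate
20 | 3,6-dibromo-2-(3,5-dibromo-2-hydroxyphenoxy)phenol (achiral) | Oc1c(Br)cc(Br)cc1Oc1c(Br)ccc(Br)c1O | target

## Step count and risks
Total steps: 9. Longest linear sequence: 9 steps (1 → 20). Compounds 5, 7 and 11 are bought and enter directly.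

**Step 1** may fail through lithiation next to a bromine only, halogen dance, or benzyne loss.
- The fallback sets out from 1 and comes back at 4 without any aryl anion.
- BBr3 in CH2Cl2 demethylates 1 to 2,5-dibromophenol F1.
- Magnesium-mediated ortho-formylation (MgCl2, Et3N, paraformaldehyde, MeCN, reflux) can only reach the single free ortho position and gives 3,6-dibromo-2-hydroxybenzaldehyde F2.
- Dakin oxidation (H2O2, aq NaOH) gives 3,6-dibromobenzene-1,2-diol F3.
- Mono-O-methylation of this symmetric catechol (MeI 1.0 equiv, Li2CO3, DMF) gives 4. The catechol is more acidic than the product, which favours the mono-ether.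

**Step 4** may fail through a second addition of acrolein to 12 or polymerisation of acrolein.
- The fallback sets out from 10 and comes back at 12. It replaces the conjugate addition by an enolate alkylation with a masked aldehyde.
- The sodium enolate of 10 (NaH, DMF, 0 °C) is alkylated with 2-(2-bromoethyl)-1,3-dioxolane (cat. NaI, 60 °C). This gives tert-butyl 2-[2-(3,6-dibromo-2-methoxyphenoxy)acetyl]-4-(1,3-dioxolan-2-yl)butanoate F4.
- PPTS in wet acetone at reflux then unmasks the aldehyde to give 12.

**Step 5** may fail because the acid cascade stalls at pyran or hemiacetal forms, or gives tar at the temperature needed for ester loss.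
- The fallback sets out from 12 and comes back at 19. It aromatises before the carboxyl group is removed.
- Catalytic piperidinium acetate in toluene at 60 °C closes the ring to 13, which is now isolated.
- The cyclohexadienol tautomer of 13 is dehydrogenated by DDQ in dioxane to tert-butyl 3-(3,6-dibromo-2-methoxyphenoxy)-2-hydroxybenzoate F5.
- TFA in CH2Cl2 gives 3-(3,6-dibromo-2-methoxyphenoxy)-2-hydroxybenzoic acid F6.
- Br2 (2.2 equiv) in aqueous AcOH brominates para to the OH. It then attacks ipso at the carboxyl-bearing ortho carbon with loss of CO2 (bromodecarboxylation of a salicylic acid), giving 19 directly.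

## Further compounds
F1 | step 1 | 2,5-dibromophenol | Oc1cc(Br)ccc1Br
F2 | step 1 | 3,6-dibromo-2-hydroxybenzaldehyde | O=Cc1c(O)c(Br)ccc1Br
F3 | step 1 | 3,6-dibromobenzene-1,2-diol | Oc1c(O)c(Br)ccc1Br
F4 | step 4 | tert-butyl 2-[2-(3,6-dibromo-2-methoxyphenoxy)acetyl]-4-(1,3-dioxolan-2-yl)butanoate (racemic) | CC(C)(C)OC(=O)C(CCC1OCCO1)C(=O)COc1c(Br)ccc(Br)c1OC
F5 | step 5 | tert-butyl 3-(3,6-dibromo-2-methoxyphenoxy)-2-hydroxybenzoate | CC(C)(C)OC(=O)c1cccc(Oc2c(Br)ccc(Br)c2OC)c1O
F6 | step 5 | 3-(3,6-dibromo-2-methoxyphenoxy)-2-hydroxybenzoic acid | OC(=O)c1cccc(Oc2c(Br)ccc(Br)c2OC)c1O
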